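(The runs were computed from invented constants, and the scatter is random.)

The target costs one electrophile and one nucleophile, so I asked what each flask could make before asking how fast.

| flask | electrophile | nucleophile | remark | time |
|---|---|---|---|---|
| Monday's | 10 mM | 0.90 equiv | run made earlier |  |
| Friday's | 40 mM | 0.90 equiv | run made earlier |  |
| Sunday's | 20 mM | 1.4 equiv | run made earlier |  |
| flask | 20 mM | 0.900 equiv |  | 12 h |

| run | time / h | electrophile / % | target / % |
|---|---|---|---|
| Monday's | 0.500 | 23.2 | 77.1 |
| Monday's | 1.33 | 13.2 | 85.4 |
| Monday's | 2.50 | 11.6 | 89.1 |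
| Monday's | 4.00 | 9.8 | 89.6 |
| Monday's | 6.00 | 10.1 | 89.8 |
| Monday's | 8.00 | 10.0 | 90.0 |
| Monday's | 10.0 | 9.3 | 89.9 |
| Friday's | 1.33 | 10.3 | 89.0 |
| Friday's | 3.00 | 9.7 | 90.3 |
| Friday's | 4.00 | 11.1 | 90.3 |
| Friday's | 6.00 | 9.0 | 90.1 |
| Friday's | 8.00 | 9.7 | 90.2 |
| Friday's | 10.0 | 9.7 | 90.0 |
| Sunday's | 2.00 | 0.3 | 99.7 |
| Sunday's | 4.00 | 0.1 | 100.0 |
| Sunday's | 6.00 | 0.6 | 99.3 |
| Sunday's | 8.00 | 0 | 99.5 |
| Sunday's | 10.0 | 0.5 | 99.5 |

(readings scatter by 0.5 percentage points)

- what is said of acid set free includes crystals
- crystals is a solid; its amount is given per volume of the solution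
- what may be going on: crystals <-> acid set free; electrophile + nucleophile -> acid set free + target; nucleophile + acid set free <-> protonated nucleophile
- the earlier runs do not show how much of nucleophile is bound; that part of a forecast is a guess

1. part of the electrophile that has reacted at 12 h
2. share of the unused nucleophile that is free and not bound as protonated nucleophile, at 12 h

For the new flask I reckoned a ceiling C = 90.0%: the lesser of the nucleophile equivalents and one, as a percentage of the electrophile charged. Monday's run ended at 89.9% target and Friday's at 90.0%, against a C of 90.0% with nucleophile as limiting reagent; Sunday's ended at 99.5%, against 100%. Monday's run was flat by 4.00 h, earlier than the 12 h asked, so I expected this flask to stand at C = 90.0%.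

The forecast gave the part of the electrophile reacted as c = 90% (89% to 91%) and the free share of the unused nucleophile as fr = 65% (15% to 98%), the second being “a guess, leaning towards mostly free”.

The flask gave c = 90.0%, against C = 90.0%, and fr = 7.36%, which is 58 percentage points below the forecast.

    crystals ⇌ acid set free, rate k1*(cs1 - [acid set free]) while solid is left; crystals form when [acid set free] > cs1 (solubility = 0.370 mM, k = 0.220 s⁻¹)
    electrophile + nucleophile → acid set free + target (k = 3.20 L mol⁻¹ s⁻¹)
    nucleophile + acid set free ⇌ protonated nucleophile, settled at all times (K = 34000 L mol⁻¹)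

In this flask the nucleophile's half-life by the conversion step was 0.33 min at 0.0139 h, short against the 12 h of the run. The same flask with 0.540 equiv of nucleophile, where C is 54.0%, gave c = 54.0% and fr = 7.36%.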